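**Retrosynthetic overview**
1. Target 8 ⇐ dienol dibenzoate 7 by hydroxyl-directed syn-epoxidation of the trisubstituted alkene; the oxirane is the only ring made and it is made last.
2. 7 ⇐ 5 by benzoylation of the primary and the distal ring oxygen while the proximal ring oxygen is masked as a silyl ether (6), then desilylation.
3. 5 ⇐ 2 by marking the distal hydroxyl with a sacrificial pivalate (3), silylating the proximal one (4), and one hydride reduction that turns CO2Et into CH2OH and strips the pivalate.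
4. 2 ⇐ ethyl benzoate 1 by dioxygenase-catalysed arene cis-dihydroxylation; the carbocycle is the original benzene ring and both carbinol stereocentres arise in this one enzymatic step.

Assumption: the SMILES is read as having the oxirane oxygen, the free hydroxyl and the ring benzoate all on one face, i.e. [(1S,2S,3S,6R)-3-(benzoyloxy)-2-hydroxy-7-oxabicyclo[4.1.0]hept-4-en-1-yl]methyl benzoate, and the recombinant whole-cell biocatalyst is taken as an available catalyst.

**Route**

Step 1
Reactants: 1 ethyl benzoate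
Product: 2 ethyl (5S,6R)-5,6-dihydroxycyclohexa-1,3-diene-1-carboxylate
Conditions: E. coli JM109(pDTG601A) whole cells expressing toluene dioxygenase (an arene cis-dihydroxylating dioxygenase, oxidoreductase class), IPTG, glucose feed, air, pH 6.8 mineral medium, 35 °C; EtOAc extraction
Reagents that add atoms: dioxygen, O=O
Why: Enzymatic arene cis-dihydroxylation adds both atoms of O2 to one face of the 2,3-bond of the achiral arene inside the chiral active site, so the two carbinol centres (5S,6R) are created together, cis and essentially enantiopure, by asymmetric biocatalysis.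

Step 2
Reactants: 2 ethyl (5S,6R)-5,6-dihydroxycyclohexa-1,3-diene-1-carboxylate
Product: 3 ethyl (5S,6R)-5-[(2,2-dimethylpropanoyl)oxy]-6-hydroxycyclohexa-1,3-diene-1-carboxylate
Conditions: PivCl (1.05 equiv), pyridine, CH2Cl2, −40 → −10 °C
Reagents that add atoms: pivaloyl chloride, CC(C)(C)C(=O)Cl
Why: Sterically controlled regioselective O-acylation puts the bulky acyl group on the pseudo-equatorial C5 hydroxyl remote from the ester, because the C6 hydroxyl is pseudo-axial, flanked by the ester-bearing sp2 carbon and hydrogen-bonded to the ester carbonyl; no stereocentre is touched.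

Step 3
Reactants: 3 ethyl (5S,6R)-5-[(2,2-dimethylpropanoyl)oxy]-6-hydroxycyclohexa-1,3-diene-1-carboxylate
Product: 4 ethyl (5S,6R)-5-[(2,2-dimethylpropanoyl)oxy]-6-[(triethylsilyl)oxy]cyclohexa-1,3-diene-1-carboxylate
Conditions: Et3SiOTf (1.3 equiv), 2,6-lutidine, CH2Cl2, −78 → −30 °C
Reagents that add atoms: triethylsilyl trifluoromethanesulfonate, CC[Si](CC)(CC)OS(=O)(=O)C(F)(F)F
Why: Silyl triflate O-silylation is fast enough at −78 °C to cap the hindered C6 hydroxyl before any 1,2-pivaloyl migration, which fixes the distinction between the two ring oxygens.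

Step 4
Reactants: 4 ethyl (5S,6R)-5-[(2,2-dimethylpropanoyl)oxy]-6-[(triethylsilyl)oxy]cyclohexa-1,3-diene-1-carboxylate
Product: 5 (1S,6R)-5-(hydroxymethyl)-6-[(triethylsilyl)oxy]cyclohexa-2,4-dien-1-ol
Conditions: iBu2AlH (6 equiv), CH2Cl2, −78 → −40 °C; EtOAc quench, aq. KNaC4H4O6
Reagents that add atoms: none
Why: Hydride reduction with a Lewis-acidic aluminium hydride gives 1,2-reduction of the conjugated ester to the allylic alcohol and cleaves the sacrificial pivalate in the same operation, leaving the silyl ether, the diene and both stereocentres untouched.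

Step 5
Reactants: 5 (1S,6R)-5-(hydroxymethyl)-6-[(triethylsilyl)oxy]cyclohexa-2,4-dien-1-ol
Product: 6 [(5S,6R)-5-(benzoyloxy)-6-[(triethylsilyl)oxy]cyclohexa-1,3-dien-1-yl]methyl benzoate
Conditions: BzCl (3 equiv), pyridine, DMAP (cat.), CH2Cl2, 0 °C → rt
Reagents that add atoms: benzoyl chloride, O=C(Cl)c1ccccc1
Why: DMAP-catalysed acylation esterifies the only two free hydroxyls (primary and C5 secondary) while the C6 oxygen is blocked, so the benzoate pattern of the target is fixed unambiguously.

Step 6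
Reactants: 6 [(5S,6R)-5-(benzoyloxy)-6-[(triethylsilyl)oxy]cyclohexa-1,3-dien-1-yl]methyl benzoate
Product: 7 [(5S,6R)-5-(benzoyloxy)-6-hydroxycyclohexa-1,3-dien-1-yl]methyl benzoate
Conditions: HF·pyridine, pyridine, THF, 0 °C; NaHCO3 work-up
Reagents that add atoms: none
Why: Fluoride-mediated desilylation driven by the Si–F bond removes the triethylsilyl ether under buffered, non-basic conditions, so the neighbouring cis benzoate cannot migrate through an alkoxide and the acid-labile diene is spared.

Step 7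
Reactants: 7 [(5S,6R)-5-(benzoyloxy)-6-hydroxycyclohexa-1,3-dien-1-yl]methyl benzoate
Product: 8 [(1S,2S,3S,6R)-3-(benzoyloxy)-2-hydroxy-7-oxabicyclo[4.1.0]hept-4-en-1-yl]methyl benzoate
Conditions: VO(acac)2 (5 mol%), tBuOOH (1.3 equiv, decane solution), CH2Cl2, 0 °C → rt; Na2S2O3 quench
Reagents that add atoms: tert-butyl hydroperoxide, CC(C)(C)OO
Why: In this hydroxyl-directed vanadium-catalysed epoxidation the vanadate ester of the C6 hydroxyl delivers the peroxide oxygen to the adjacent trisubstituted alkene on the hydroxyl-bearing face, setting the two oxirane centres (1S,6R) cis to the hydroxyl and leaving the disubstituted alkene, which has no free allylic hydroxyl, intact.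

**Compound list**

1 | ethyl benzoate | CCOC(=O)c1ccccc1 | starting material
2 | ethyl (5S,6R)-5,6-dihydroxycyclohexa-1,3-diene-1-carboxylate | CCOC(=O)C1=CC=C[C@H](O)[C@@H]1O | intermediate
3 | ethyl (5S,6R)-5-[(2,2-dimethylpropanoyl)oxy]-6-hydroxycyclohexa-1,3-diene-1-carboxylate | CCOC(=O)C1=CC=C[C@H](OC(=O)C(C)(C)C)[C@@H]1O | intermediate
4 | ethyl (5S,6R)-5-[(2,2-dimethylpropanoyl)oxy]-6-[(triethylsilyl)oxy]cyclohexa-1,3-diene-1-carboxylate | CCOC(=O)C1=CC=C[C@H](OC(=O)C(C)(C)C)[C@@H]1O[Si](CC)(CC)CC | intermediate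
5 | (1S,6R)-5-(hydroxymethyl)-6-[(triethylsilyl)oxy]cyclohexa-2,4-dien-1-ol | OCC1=CC=C[C@H](O)[C@@H]1O[Si](CC)(CC)CC | intermediate
6 | [(5S,6R)-5-(benzoyloxy)-6-[(triethylsilyl)oxy]cyclohexa-1,3-dien-1-yl]methyl benzoate | O=C(OCC1=CC=C[C@H](OC(=O)c2ccccc2)[C@@H]1O[Si](CC)(CC)CC)c1ccccc1 | intermediate
7 | [(5S,6R)-5-(benzoyloxy)-6-hydroxycyclohexa-1,3-dien-1-yl]methyl benzoate | O=C(OCC1=CC=C[C@H](OC(=O)c2ccccc2)[C@@H]1O)c1ccccc1 | intermediate
8 | [(1S,2S,3S,6R)-3-(benzoyloxy)-2-hydroxy-7-oxabicyclo[4.1.0]hept-4-en-1-yl]methyl benzoate | O=C(OC[C@@]12O[C@@H]1C=C[C@H](OC(=O)c1ccccc1)[C@@H]2O)c1ccccc1 | target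

**Totals and risks**

Total step count: 7. Longest linear sequence: 7 steps (1 → 8).

Step 2 (regioselective mono-pivaloylation) is the first risk, because the selectivity for the distal hydroxyl rests on steric and hydrogen-bonding arguments and could be modest. The fallback sets out from 2 and comes back at 7, and moves regiocontrol to a tin acetal at a later diol. Both hydroxyls are silylated (Et3SiCl, imidazole, DMF) to give ethyl (5S,6R)-5,6-bis[(triethylsilyl)oxy]cyclohexa-1,3-diene-1-carboxylate F1. The ester is reduced with iBu2AlH to [(5S,6R)-5,6-bis[(triethylsilyl)oxy]cyclohexa-1,3-dien-1-yl]methanol F2. The primary alcohol is benzoylated (BzCl, pyridine) to [(5S,6R)-5,6-bis[(triethylsilyl)oxy]cyclohexa-1,3-dien-1-yl]methyl benzoate F3. Both silyl groups are removed with HF·pyridine to give [(5S,6R)-5,6-dihydroxycyclohexa-1,3-dien-1-yl]methyl benzoate F4. The ring benzoate is then placed with Me2SnCl2 (cat.), BzCl and K2CO3 in THF, where the stannylene acetal activates the less hindered pseudo-equatorial distal oxygen, giving 7.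

Step 6 (desilylation next to a cis benzoate on an acid-labile diene) is the second risk, through benzoyl migration or aromatisation by loss of benzoic acid. The fallback sets out from 3 and comes back at 7, and replaces the fluoride-labile silyl ether by an acetal that is removed by transacetalisation. The C6 hydroxyl of 3 is capped with 2-methoxypropene and PPTS (cat.) to give ethyl (5S,6R)-5-[(2,2-dimethylpropanoyl)oxy]-6-[(2-methoxypropan-2-yl)oxy]cyclohexa-1,3-diene-1-carboxylate F5. Reduction with iBu2AlH gives (1S,6R)-5-(hydroxymethyl)-6-[(2-methoxypropan-2-yl)oxy]cyclohexa-2,4-dien-1-ol F6. Dibenzoylation (BzCl, pyridine, DMAP) gives [(5S,6R)-5-(benzoyloxy)-6-[(2-methoxypropan-2-yl)oxy]cyclohexa-1,3-dien-1-yl]methyl benzoate F7. The acetal is exchanged off with PPTS (cat.) in MeOH at 0 °C, with no fluoride and no alkoxide, to reach 7.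

Step 7 (directed epoxidation of the dienol dibenzoate) is the third risk: the alkene is deactivated by the allylic benzoyloxy groups, the dienol can be oxidised or can aromatise, and the vinyl oxirane is sensitive to Lewis acids. The fallback sets out from 5 and comes back at 8, and epoxidises before any benzoate is present. The silyl ether of 5 is removed with NH4F in MeOH to give (1S,2R)-3-(hydroxymethyl)cyclohexa-3,5-diene-1,2-diol F8. Its electron-rich trisubstituted alkene carries two allylic hydroxyls and is epoxidised on the hydroxyl face with VO(acac)2 (cat.) and tBuOOH (1.0 equiv) at −20 °C, giving (1S,2S,3S,6R)-1-(hydroxymethyl)-7-oxabicyclo[4.1.0]hept-4-ene-2,3-diol F9. Benzoylation with BzCl (2.1 equiv) and 2,4,6-collidine in CH2Cl2 at −40 °C takes the primary and the allylic C3 hydroxyl and leaves the C2 hydroxyl, which is wedged against the quaternary oxirane carbon, to give 8.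

**Further compounds**

F1 | step 2 | ethyl (5S,6R)-5,6-bis[(triethylsilyl)oxy]cyclohexa-1,3-diene-1-carboxylate | CCOC(=O)C1=CC=C[C@H](O[Si](CC)(CC)CC)[C@@H]1O[Si](CC)(CC)CC
F2 | step 2 | [(5S,6R)-5,6-bis[(triethylsilyl)oxy]cyclohexa-1,3-dien-1-yl]methanol | OCC1=CC=C[C@H](O[Si](CC)(CC)CC)[C@@H]1O[Si](CC)(CC)CC
F3 | step 2 | [(5S,6R)-5,6-bis[(triethylsilyl)oxy]cyclohexa-1,3-dien-1-yl]methyl benzoate | O=C(OCC1=CC=C[C@H](O[Si](CC)(CC)CC)[C@@H]1O[Si](CC)(CC)CC)c1ccccc1
F4 | step 2 | [(5S,6R)-5,6-dihydroxycyclohexa-1,3-dien-1-yl]methyl benzoate | O=C(OCC1=CC=C[C@H](O)[C@@H]1O)c1ccccc1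
F5 | step 6 | ethyl (5S,6R)-5-[(2,2-dimethylpropanoyl)oxy]-6-[(2-methoxypropan-2-yl)oxy]cyclohexa-1,3-diene-1-carboxylate | CCOC(=O)C1=CC=C[C@H](OC(=O)C(C)(C)C)[C@@H]1OC(C)(C)OC
F6 | step 6 | (1S,6R)-5-(hydroxymethyl)-6-[(2-methoxypropan-2-yl)oxy]cyclohexa-2,4-dien-1-ol | OCC1=CC=C[C@H](O)[C@@H]1OC(C)(C)OC
F7 | step 6 | [(5S,6R)-5-(benzoyloxy)-6-[(2-methoxypropan-2-yl)oxy]cyclohexa-1,3-dien-1-yl]methyl benzoate | O=C(OCC1=CC=C[C@H](OC(=O)c2ccccc2)[C@@H]1OC(C)(C)OC)c1ccccc1
F8 | step 7 | (1S,2R)-3-(hydroxymethyl)cyclohexa-3,5-diene-1,2-diol | OCC1=CC=C[C@H](O)[C@@H]1O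
F9 | step 7 | (1S,2S,3S,6R)-1-(hydroxymethyl)-7-oxabicyclo[4.1.0]hept-4-ene-2,3-diol | OC[C@@]12O[C@@H]1C=C[C@H](O)[C@@H]2O
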